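**Retrosynthetic overview**

1. Target 26 comes from 23 by C‑acylation with (S)‑2‑methylbutanoic acid; 23 from cage ketal 22 by hydrolysis; 22 from 20 by catalyst‑controlled C‑prenylation (C5 stereocentre); 20 from 18, and 18 from 16.
2. Key disconnection: the trione ring of 16 is cut at C1(spiro)–C6(=O) and at C5–C4(O). This gives the γ‑carbon and the thioester carbon of 3‑oxothioester 12 (C1–C2–C3–C4) and the C6–C5 unit as (trimethylsilyl)ketene 13.
3. Enabling feature: the ring is a cyclohexane‑1,3,5‑trione, three head‑to‑tail ketene units, and the C6(=O)–C5 pair between two quaternary carbons is a latent ketene. While C3 and C5 are bare CH2 the ring is locally symmetric, so C1 is not yet a stereocentre and the annulation is stereoconvergent.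
4. The spiro configuration is fixed afterwards by a temporary cage ketal. It is possible because C2=O and the two tertiary hydroxyls (C1', C4') are mutually cis, 1,3,5 on the cyclohexane; the same cage singles out C5 for methylation and prenylation.
5. Ring order: cyclopentane (bought as cyclopentenone) → cyclohexane (step 2) → trione ring (step 7) → temporary dioxa cage (on in step 8, off in step 11). The hydrindane stereocentres come from steps 2 and 4.

Key step: step 7

Locants: hydrindane atoms are numbered as octahydro‑1H‑indene (primed in the spiro compounds, spiro atom C6' = C1). In the trione ring C1 is the spiro carbon, C2 the carbonyl on the hydroxyl face, then C3, C4, C5 (methyl/prenyl carbon) and C6.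

Assumption: the sense of induction of the chiral catalysts in steps 2 and 10 is taken as written; if either is opposite, the quinidine‑derived pseudo‑enantiomer (step 2) or the (S,S) ligand (step 10) is the one meant.

**Route**

Step 1
Reactants: 1 nitromethane; 2 methyl 2‑(bromomethyl)prop‑2‑enoate
Product: 3 methyl 2‑methylidene‑4‑nitrobutanoate
Conditions: MeNO2 (10 equiv), Et3N (1.05 equiv), MeCN, 0 °C → rt
Reagents that add atoms: none
Why: The nitronate should displace bromide by SN2′ (conjugate addition–elimination) on the 2‑(bromomethyl)acrylate, and the large excess of nitromethane should suppress double alkylation.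

Step 2
Reactants: 3 methyl 2‑methylidene‑4‑nitrobutanoate; 4 cyclopent‑2‑en‑1‑one
Product: 6 methyl (3aS,7aS)‑4‑nitro‑1‑oxooctahydro‑1H‑indene‑6‑carboxylate, via nitro‑Michael adduct 5 (not isolated)
Conditions: 9‑amino‑9‑deoxy‑epi‑quinine (20 mol%), PhCO2H (40 mol%), toluene, rt
Reagents that add atoms: none
Why: In this amine‑catalysed Michael/Michael domino reaction the nitronate of 3 should add to the iminium ion of 4 on the face chosen by the cinchona primary amine (sets C3a), and the resulting enamine should close the cyclohexane by 6‑endo‑trig Michael addition onto the acrylate, kinetically to the cis ring fusion (sets C7a); C4 and C6 form as mixtures that are erased in steps 3 and 7.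

Step 3
Reactants: 6 methyl (3aS,7aS)‑4‑nitro‑1‑oxooctahydro‑1H‑indene‑6‑carboxylate
Product: 8 methyl (3aS,7aS)‑1,4‑dioxooctahydro‑1H‑indene‑6‑carboxylate, via potassium nitronate 7 (not isolated)
Conditions: K2CO3, MeOH, 0 °C; then KHSO5 (Oxone), Na2HPO4, MeOH/H2O, 0 °C → rt
Reagents that add atoms: potassium peroxymonosulfate, [K+].[O-]S(=O)(=O)OO (gives the carbonyl oxygen)
Why: In this oxidative Nef reaction the nitronate should be oxidised at carbon by the peroxide and lose nitrite, under buffered conditions mild enough to keep the cis ring fusion.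

Step 4
Reactants: 8 methyl (3aS,7aS)‑1,4‑dioxooctahydro‑1H‑indene‑6‑carboxylate
Product: 9 methyl (1R,3aS,4R,7aS)‑1,4‑dihydroxy‑1,4‑dimethyloctahydro‑1H‑indene‑6‑carboxylate
Conditions: MeMgBr (2.6 equiv), CeCl3 (2.6 equiv), THF, −78 °C; aq. NH4Cl
Reagents that add atoms: methylmagnesium bromide, C[Mg]Br
Why: Organocerium 1,2‑addition should reach both ketones from the convex face of the cis‑hydrindanedione (anti to the other ring), so each methyl ends cis to the ring‑fusion hydrogens and each hydroxyl on the concave face; the non‑basic reagent should avoid enolisation and spare the ester at −78 °C.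

Step 5
Reactants: 9 methyl (1R,3aS,4R,7aS)‑1,4‑dihydroxy‑1,4‑dimethyloctahydro‑1H‑indene‑6‑carboxylate
Product: 10 methyl (1R,3aS,4R,7aS)‑1,4‑dimethyl‑1,4‑bis(trimethylsilyloxy)octahydro‑1H‑indene‑6‑carboxylate
Conditions: Me3SiOTf (2.4 equiv), 2,6‑lutidine (3 equiv), CH2Cl2, −78 → 0 °C
Reagents that add atoms: trimethylsilyl trifluoromethanesulfonate, C[Si](C)(C)OS(=O)(=O)C(F)(F)F
Why: Silyl triflate silylation should cap both tertiary alcohols so that no alkoxide competes in steps 6 and 7; the groups are lost in the acidic work‑up of step 7.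

Step 6
Reactants: 10 methyl (1R,3aS,4R,7aS)‑1,4‑dimethyl‑1,4‑bis(trimethylsilyloxy)octahydro‑1H‑indene‑6‑carboxylate; 11 S‑tert‑butyl ethanethioate
Product: 12 S‑tert‑butyl 3‑[(1R,3aS,4R,7aS)‑1,4‑dimethyl‑1,4‑bis(trimethylsilyloxy)octahydro‑1H‑inden‑6‑yl]‑3‑oxopropanethioate
Conditions: 11 (3 equiv), LiN(SiMe3)2 (3 equiv), THF, −78 °C; then 10, −78 → 0 °C; aq. NH4Cl
Reagents that add atoms: none
Why: In this crossed Claisen condensation the lithium thioester enolate should be acylated by the methyl ester, and deprotonation of the 3‑oxothioester product should drive the equilibrium.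

Step 7
Reactants: 12 S‑tert‑butyl 3‑[(1R,3aS,4R,7aS)‑1,4‑dimethyl‑1,4‑bis(trimethylsilyloxy)octahydro‑1H‑inden‑6‑yl]‑3‑oxopropanethioate; 13 (trimethylsilyl)ketene
Product: 16 (1'R,3a'S,4'R,7a'S)‑1',4'‑dihydroxy‑1',4'‑dimethyloctahydrospiro[cyclohexane‑1,6'‑indene]‑2,4,6‑trione, via γ‑acylated dienolate 14 (not isolated), via C‑silyl spirotrione 15 (not isolated)
Conditions: LiN(iPr)2 (2.2 equiv), THF, −78 → −20 °C; 13 (1.2 equiv), −78 °C → rt; then 1 M HCl, THF/MeOH, rt
Reagents that add atoms: none
Why: Proposed new method: the γ‑carbon (C6 of the hydrindane) of the 3‑oxothioester dianion should add to the carbonyl carbon of the silylketene to give the α‑silyl ketone enolate 14, whose silyl‑bearing carbon then attacks the thioester carbon and expels tert‑butylthiolate (Claisen/Dieckmann‑type closure, 6‑exo‑trig) to give 15; the acid work‑up cleaves the C–Si bond of the α‑silyl 1,3‑diketone and both silyl ethers. The closest known chemistry is the γ‑acylation of 1,3‑dicarbonyl dianions followed by Claisen cyclisation of the resulting triketo ester to a phloroglucinol‑type trione, the alkoxide‑mediated conversion of dimethylketene dimer into its cyclic trimer, and the addition of organolithiums and enolates to silylketenes. The step builds the whole trione ring and the quaternary spiro carbon but no new stereocentre, because the new ring is locally symmetric: both C6 epimers of 12 and both faces of the planar γ‑enolate converge on the single compound 16. It needs γ‑ over α‑C‑acylation and C‑ over O‑acylation in the ring closure; the first should be secured by the dianion (the γ‑carbon is the last‑formed and most nucleophilic site), the second by the soft thioester electrophile and by the stabilised trione enolate as thermodynamic sink.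

Step 8
Reactants: 16 (1'R,3a'S,4'R,7a'S)‑1',4'‑dihydroxy‑1',4'‑dimethyloctahydrospiro[cyclohexane‑1,6'‑indene]‑2,4,6‑trione
Product: 18 cage ketal of 16 (C2 ketalised by the C1' and C4' oxygens), via cyclic enol ether 17 (not isolated)
Conditions: PPTS (10 mol%), 4 Å MS, benzene, 60 °C
Reagents that add atoms: none
Why: In this acid‑catalysed intramolecular ketalisation with removal of water only the ring carbonyl cis to both tertiary hydroxyls can be reached, first by the C1' hydroxyl (six‑membered ring, enol ether 17) and then by the C4' hydroxyl (five‑membered ring), so the cage should make the spiro carbon a stereocentre of the required configuration and leave C5 as the only doubly activated methylene.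

Step 9
Reactants: 18 cage ketal of 16
Product: 20 5‑methyl cage ketal, via 5‑methylidene cage ketal 19 (not isolated)
Conditions: aq. HCHO (1.2 equiv), Hantzsch ester (1.1 equiv), L‑proline (10 mol%), CH2Cl2, rt
Reagents that add atoms: formaldehyde, C=O
Why: Organocatalytic reductive alkylation (Knoevenagel condensation to 19, then conjugate hydride transfer from the Hantzsch ester) should mono‑methylate the 1,3‑diketone methylene without O‑alkylation; the new CH centre is enolisable and of no consequence.

Step 10
Reactants: 20 5‑methyl cage ketal; 21 3‑methylbut‑2‑en‑1‑yl acetate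
Product: 22 (5R)‑5‑methyl‑5‑(3‑methylbut‑2‑en‑1‑yl) cage ketal
Conditions: Pd2(dba)3 (2.5 mol%), (R,R)‑DACH‑phenyl bisphosphine ligand [N,N'‑(1R,2R)‑cyclohexane‑1,2‑diylbis(2‑diphenylphosphinobenzamide)] (7.5 mol%), Cs2CO3 (1.1 equiv), CH2Cl2, rt
Reagents that add atoms: none
Why: In this Tsuji–Trost asymmetric allylic alkylation zerovalent palladium should ionise the prenyl acetate, and the 2‑methyl‑1,3‑diketone enolate should attack the unsubstituted terminus of the dimethylallyl ligand (linear prenyl) on the enolate face selected by the chiral pocket of the ligand, setting the quaternary C5 stereocentre under catalyst control.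

Step 11
Reactants: 22 (5R)‑5‑methyl‑5‑(3‑methylbut‑2‑en‑1‑yl) cage ketal
Product: 23 (5R,1'R,3a'S,4'R,7a'S)‑1',4'‑dihydroxy‑1',4',5‑trimethyl‑5‑(3‑methylbut‑2‑en‑1‑yl)octahydrospiro[cyclohexane‑1,6'‑indene]‑2,4,6‑trione (spiro carbon as in 26)
Conditions: 1 M HCl, THF, rt
Reagents that add atoms: water, O
Why: Acid hydrolysis of the ketal through its oxocarbenium ion should return the C2 carbonyl and both tertiary alcohols, driven by excess water and by enolisation of the freed 1,3‑diketone; no stereocentre is touched and the quaternary C5 cannot epimerise.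

Step 12
Reactants: 23 spirotrione diol with quaternary C5; 24 (S)‑2‑methylbutanoic acid
Product: 26 target, via enol ester 25 (not isolated)
Conditions: DCC (1.2 equiv), DMAP (0.3 equiv), CH2Cl2, 0 °C → rt
Reagents that add atoms: none
Why: Carbodiimide/DMAP C‑acylation of the cyclic 1,3‑diketone (O‑acylation to 25, then DMAP‑mediated 1,3‑acyl shift to carbon, Steglich/Fries type) should occur at C3, the only enolisable ring carbon; the tertiary alcohols should not react and the mild conditions should keep the (S) centre of the acid.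

**Compound list**

1 | nitromethane | C[N+](=O)[O-] | starting material
2 | methyl 2‑(bromomethyl)prop‑2‑enoate | C=C(CBr)C(=O)OC | starting material
3 | methyl 2‑methylidene‑4‑nitrobutanoate | C=C(CC[N+](=O)[O-])C(=O)OC | intermediate
4 | cyclopent‑2‑en‑1‑one | O=C1C=CCC1 | starting material
5 | methyl 2‑methylidene‑4‑nitro‑4‑[(1S)‑3‑oxocyclopentyl]butanoate (C4 epimers) | O=C1C[C@H](CC1)C(CC(=C)C(=O)OC)[N+](=O)[O-] | intermediate (not isolated)
6 | methyl (3aS,7aS)‑4‑nitro‑1‑oxooctahydro‑1H‑indene‑6‑carboxylate (cis‑fused; C4 and C6 epimers) | COC(=O)C1C[C@H]2[C@H](CCC2=O)C(C1)[N+](=O)[O-] | intermediate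
7 | potassium nitronate of 6 | COC(=O)C1C[C@H]2[C@H](CCC2=O)C(C1)=[N+]([O-])[O-].[K+] | intermediate (not isolated)
8 | methyl (3aS,7aS)‑1,4‑dioxooctahydro‑1H‑indene‑6‑carboxylate (cis‑fused; C6 epimers) | COC(=O)C1C[C@H]2[C@H](CCC2=O)C(=O)C1 | intermediate
9 | methyl (1R,3aS,4R,7aS)‑1,4‑dihydroxy‑1,4‑dimethyloctahydro‑1H‑indene‑6‑carboxylate (both OH trans to the ring‑fusion H; C6 epimers) | COC(=O)C1C[C@H]2[C@H](CC[C@@]2(C)O)[C@](C)(O)C1 | intermediate
10 | methyl (1R,3aS,4R,7aS)‑1,4‑dimethyl‑1,4‑bis(trimethylsilyloxy)octahydro‑1H‑indene‑6‑carboxylate | COC(=O)C1C[C@H]2[C@H](CC[C@@]2(C)O[Si](C)(C)C)[C@](C)(O[Si](C)(C)C)C1 | intermediate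
11 | S‑tert‑butyl ethanethioate | CC(=O)SC(C)(C)C | starting material
12 | S‑tert‑butyl 3‑[(1R,3aS,4R,7aS)‑1,4‑dimethyl‑1,4‑bis(trimethylsilyloxy)octahydro‑1H‑inden‑6‑yl]‑3‑oxopropanethioate (C6 epimers) | CC(C)(C)SC(=O)CC(=O)C1C[C@H]2[C@H](CC[C@@]2(C)O[Si](C)(C)C)[C@](C)(O[Si](C)(C)C)C1 | intermediate
13 | (trimethylsilyl)ketene, 2‑(trimethylsilyl)ethenone | C[Si](C)(C)C=C=O | starting material
14 | S‑tert‑butyl 3‑oxo‑3‑{6‑[(trimethylsilyl)acetyl]‑1,4‑dimethyl‑1,4‑bis(trimethylsilyloxy)octahydro‑1H‑inden‑6‑yl}propanethioate, present as its dilithium dienolate | CC(C)(C)SC(=O)CC(=O)C1(C(=O)C[Si](C)(C)C)C[C@H]2[C@H](CC[C@@]2(C)O[Si](C)(C)C)[C@](C)(O[Si](C)(C)C)C1 | intermediate (not isolated)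
15 | 5‑(trimethylsilyl) spirotrione bis(trimethylsilyl ether), present as its lithium enolate | O=C1CC(=O)C([Si](C)(C)C)C(=O)C12C[C@H]3[C@H](CC[C@@]3(C)O[Si](C)(C)C)[C@](C)(O[Si](C)(C)C)C2 | intermediate (not isolated)
16 | (1'R,3a'S,4'R,7a'S)‑1',4'‑dihydroxy‑1',4'‑dimethyloctahydrospiro[cyclohexane‑1,6'‑indene]‑2,4,6‑trione (spiro carbon not a stereocentre) | O=C1CC(=O)CC(=O)C12C[C@H]3[C@H](CC[C@@]3(C)O)[C@](C)(O)C2 | intermediate
17 | cyclic enol ether of 16: C2–O–C1' vinylogous ester, C4'–OH free | O=C1CC(=O)[C@]2(C[C@H]3[C@H](CC[C@@]3(C)O4)[C@](C)(O)C2)C4=C1 | intermediate (not isolated)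
18 | cage ketal of 16: C2 bonded to the C1' oxygen and the C4' oxygen, C4 and C6 ketones, spiro carbon configured as in 26 | O=C1CC(=O)[C@]2(C[C@H]3[C@H](CC[C@@]3(C)O4)[C@](C)(O5)C2)[C@@]45C1 | intermediate
19 | 5‑methylidene cage ketal | O=C1C(=C)C(=O)[C@]2(C[C@H]3[C@H](CC[C@@]3(C)O4)[C@](C)(O5)C2)[C@@]45C1 | intermediate (not isolated)
20 | 5‑methyl cage ketal (C5 epimers, enolisable) | O=C1C(C)C(=O)[C@]2(C[C@H]3[C@H](CC[C@@]3(C)O4)[C@](C)(O5)C2)[C@@]45C1 | intermediate
21 | 3‑methylbut‑2‑en‑1‑yl acetate (prenyl acetate) | CC(=O)OCC=C(C)C | starting material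
22 | (5R)‑5‑methyl‑5‑(3‑methylbut‑2‑en‑1‑yl) cage ketal | O=C1[C@@](C)(CC=C(C)C)C(=O)[C@]2(C[C@H]3[C@H](CC[C@@]3(C)O4)[C@](C)(O5)C2)[C@@]45C1 | intermediate
23 | (5R,1'R,3a'S,4'R,7a'S)‑1',4'‑dihydroxy‑1',4',5‑trimethyl‑5‑(3‑methylbut‑2‑en‑1‑yl)octahydrospiro[cyclohexane‑1,6'‑indene]‑2,4,6‑trione (spiro carbon as in 26) | O=C1[C@@](C)(CC=C(C)C)C(=O)[C@]2(C[C@H]3[C@H](CC[C@@]3(C)O)[C@](C)(O)C2)C(=O)C1 | intermediate
24 | (S)‑2‑methylbutanoic acid | CC[C@H](C)C(=O)O | starting material
25 | C4 enol (S)‑2‑methylbutanoate of 23 | O=C1C=C(OC(=O)[C@@H](C)CC)[C@@](C)(CC=C(C)C)C(=O)[C@]12C[C@H]3[C@H](CC[C@@]3(C)O)[C@](C)(O)C2 | intermediate (not isolated)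
26 | target | CC[C@H](C)C(=O)C1=C(O)[C@@](C)(CC=C(C)C)C(=O)[C@]2(C[C@H]3[C@H](CC[C@@]3(C)O)[C@](C)(O)C2)C1=O | target

**Step count and risks**

Total steps: 12. Longest linear sequence: 12 steps (1 and 2 to 26); the other inputs (4, 11, 13, 21, 24) are bought.

Steps most likely to fail:

First, step 7 (the proposed new annulation). γ‑Deprotonation at the tertiary ring carbon may stay incomplete, the ketene may be consumed by oligomerisation or attacked through the α‑carbon, and the ring closure may stall through O‑acylation or carbon‑to‑oxygen silyl migration. The fallback uses known chemistry and sets out from 12. The dianion (LiN(iPr)2, 2.2 equiv) is acylated at the γ‑carbon with N‑methoxy‑N‑methylacetamide to give S‑tert‑butyl 3‑[6‑acetyl‑1,4‑dimethyl‑1,4‑bis(trimethylsilyloxy)octahydro‑1H‑inden‑6‑yl]‑3‑oxopropanethioate F1. NaOMe in MeOH then closes the ring by Claisen condensation of the methyl ketone onto the thioester (the classical triketo‑ester to phloroglucinol‑trione cyclisation), and dilute HCl removes the silyl ethers. The fallback comes back to the route at 16.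

Second, step 8 (cage ketal). The Brønsted acid may eliminate a tertiary alcohol, may join C1' and C4' through a cyclic ether, or the reaction may stop at the enol‑ether stage. The fallback sets out from 15: step 7 is quenched with pH 7 buffer so that only the C–Si bond is lost and the spirotrione bis(trimethylsilyl ether) F2 is isolated. An aprotic silyl‑transfer ketalisation (catalytic Me3SiOTf with N,O‑bis(trimethylsilyl)acetamide, CH2Cl2, −78 → −20 °C) then lets the two silyl ethers add to the C2 carbonyl with loss of hexamethyldisiloxane. The fallback comes back at 18.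

Third, step 10 (asymmetric prenylation). The ligand may discriminate poorly between the enolate faces or be mismatched with the chiral cage, and O‑prenylation or attack at the substituted allyl terminus may compete. The fallback sets out from 20 and replaces π‑allyl‑metal control by chiral ion‑pair control: prenyl bromide, solid Cs2CO3 and an N‑spiro binaphthyl‑derived quaternary ammonium bromide as phase‑transfer catalyst in toluene at −20 °C. It comes back at 22 and makes no compound outside the list (F0).

Further compounds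
F1 | step 7 | S‑tert‑butyl 3‑[6‑acetyl‑1,4‑dimethyl‑1,4‑bis(trimethylsilyloxy)octahydro‑1H‑inden‑6‑yl]‑3‑oxopropanethioate | CC(=O)C1(C(=O)CC(=O)SC(C)(C)C)C[C@H]2[C@H](CC[C@@]2(C)O[Si](C)(C)C)[C@](C)(O[Si](C)(C)C)C1
F2 | step 8 | (1'R,3a'S,4'R,7a'S)‑1',4'‑dimethyl‑1',4'‑bis(trimethylsilyloxy)octahydrospiro[cyclohexane‑1,6'‑indene]‑2,4,6‑trione | O=C1CC(=O)CC(=O)C12C[C@H]3[C@H](CC[C@@]3(C)O[Si](C)(C)C)[C@](C)(O[Si](C)(C)C)C2
F0 | step 10 | none | none
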